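Ring B is read as an isophorone-type unit: C5–C6–C7 is the α,α′ axis of a methyl ketone (temporary C6 carbonyl) and C8–C9–C10 is an enone (C8 carbonyl, C9=C10). In one base-mediated operation an open-chain keto-enone ester closes ring A by Michael addition (C5–C10) and ring B by aldol condensation (C7–C8); the quaternary C4 centre, made from a Meyers lactam, relays configuration to C5 and C10. The C6 carbonyl is then erased by epoxidation and Wharton transposition, which plants the 8α-hydroxyl. The C13(16)-ene diol side chain is added last by Negishi coupling with a glyceraldehyde-derived bromoalkene.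

Key step: step 7

Remark: labdane numbering is used (ring A = C1–C5 and C10; ring B = C5–C10; side chain C11–C16; C17 on C8; C18 and C19 on C4; C20 on C10), and lactam 1, ether 7 and aldehyde 21 are taken as purchasable.

Step 1
Reactants: 1 (3S,7aR)-3-isopropyl-7a-methyltetrahydropyrrolo[2,1-b][1,3]oxazol-5(6H)-one
Product: 2 (3S,7aR)-3-isopropyl-6,7a-dimethyltetrahydropyrrolo[2,1-b][1,3]oxazol-5(6H)-one (C6 epimers)
Conditions: LiN(iPr)2, THF, −78 °C; MeI
Reagents that add atoms: iodomethane CI
Why: Enolate alkylation of the Meyers bicyclic lactam; the C6 centre forms as an epimer mixture, which does not matter because it is re-enolised in step 2.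

Step 2
Reactants: 2 (3S,7aR)-3-isopropyl-6,7a-dimethyltetrahydropyrrolo[2,1-b][1,3]oxazol-5(6H)-one; 3 1,3-dibromopropane
Product: 4 (3S,6S,7aR)-6-(3-bromopropyl)-3-isopropyl-6,7a-dimethyltetrahydropyrrolo[2,1-b][1,3]oxazol-5(6H)-one
Conditions: LiN(iPr)2, THF, −78 °C; 3 (4 equiv), −78 → −30 °C
Reagents that add atoms: none
Why: Second Meyers lactam alkylation, in which the enolate should take the electrophile on the endo (concave) face, anti to the angular methyl, so that the quaternary centre that becomes C4 is set as S.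

Step 3
Reactants: 4 (3S,6S,7aR)-6-(3-bromopropyl)-3-isopropyl-6,7a-dimethyltetrahydropyrrolo[2,1-b][1,3]oxazol-5(6H)-one
Product: 5 methyl (2S)-5-bromo-2-methyl-2-(2-oxopropyl)pentanoate
Conditions: H2SO4 (1 M), MeOH, reflux; NaHCO3 work-up
Reagents that add atoms: methanol CO; water O
Why: Acid methanolysis of the N-acyl N,O-ketal (the standard cleavage of these lactams) should release the methyl ketone and the methyl ester without touching the quaternary centre.

Step 4
Reactants: 6 pentane-2,4-dione; 7 benzyl 2-bromoethyl ether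
Product: 8 3-[2-(benzyloxy)ethyl]pentane-2,4-dione
Conditions: K2CO3, NaI (cat.), acetone, reflux
Reagents that add atoms: none
Why: C-alkylation of the acetylacetone anion (SN2, assisted by in situ Finkelstein exchange) installs C11–C12 on the future C9.

Step 5
Reactants: 8 3-[2-(benzyloxy)ethyl]pentane-2,4-dione
Product: 9 3-[2-(benzyloxy)ethyl]-4-oxopent-2-en-2-yl trifluoromethanesulfonate (E/Z mixture)
Conditions: Tf2O, Et3N, CH2Cl2, −78 → 0 °C
Reagents that add atoms: triflic anhydride O=S(=O)(OS(=O)(=O)C(F)(F)F)C(F)(F)F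
Why: O-sulfonylation of the enol of the symmetric 1,3-diketone gives the vinylogous acyl triflate; alkene geometry is irrelevant because C9 and C10 are set in step 7.

Step 6
Reactants: 5 methyl (2S)-5-bromo-2-methyl-2-(2-oxopropyl)pentanoate; 9 3-[2-(benzyloxy)ethyl]-4-oxopent-2-en-2-yl trifluoromethanesulfonate
Product: 11 methyl (2S)-7-acetyl-9-(benzyloxy)-2,6-dimethyl-2-(2-oxopropyl)non-6-enoate (E/Z mixture), via alkylzinc bromide 10 (not isolated)
Conditions: Zn dust, LiCl, THF, 50 °C; then 9, Pd(OAc)2 (3 mol %), SPhos (6 mol %), THF, 40 °C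
Reagents that add atoms: none
Why: Zinc insertion and Negishi coupling join C1 to C10, since β-triflyloxy enones undergo fast oxidative addition and alkylzinc halides tolerate the ketone and ester.

Step 7
Reactants: 11 methyl (2S)-7-acetyl-9-(benzyloxy)-2,6-dimethyl-2-(2-oxopropyl)non-6-enoate
Product: 15 methyl 12-(benzyloxy)-6-oxo-13,14,15,16-tetranorlabd-7-en-19-oate (5α-H; 9α-H; 10β-CH3; 4β-CO2CH3), via Michael adduct 12 (not isolated), via ketol 13 (not isolated), via deconjugated enone 14 (not isolated)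
Conditions: KOtBu (5 equiv), t-BuOH/THF, 0 → 45 °C; inverse quench into AcOH/THF, −78 °C; then (CO2H)2 (cat.), EtOH, 0 °C → rt
Reagents that add atoms: none
Why: KOtBu generates the C5 enolate of the C6 methyl ketone, which adds to C10 of the enone (6-exo-trig Michael addition, ring A); the C7 enolate of the same ketone then attacks the C8 carbonyl (6-(enolendo)-exo-trig aldol, ring B) and ketol 13 loses water by E1cB, an intramolecular Robinson-type Michael–aldol condensation whose closest known case is the base-mediated formation of isophorone from acetone and mesityl oxide. The Michael step is reversible, so C10 and C5 should settle relative to the fixed C4 centre in the ring-A chair that keeps the C5 acetyl and the C9 arm equatorial and the C10 methyl axial, with the ester rather than the C4 methyl in the axial site syn to it (smaller 1,3-diaxial strain); C5 stays epimerisable next to the C6 carbonyl and should end trans (5α-H). Excess base holds the enone as its linear dienolate, so C9 is set last: kinetic C7 protonation on the acetic acid quench gives 14, and acid-catalysed reconjugation through the dienol should protonate C9 axially from the α face, anti to the C10 methyl (the pattern of the Δ5 to Δ4 isomerisation of 3-keto steroids). The step needs C5 and not C7 as Michael donor, which ring size secures (six- against eight-membered), and the aldol direction C7 to C8 rather than C17 to C6, which the two quaternary carbons flanking C5 should secure by shielding the C6 carbonyl. The quaternary C4 has no α-hydrogen, so no ester-enolate Michael addition can compete.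

Step 8
Reactants: 15 methyl 12-(benzyloxy)-6-oxo-13,14,15,16-tetranorlabd-7-en-19-oate
Product: 16 methyl 12-(benzyloxy)-7α,8α-epoxy-6-oxo-13,14,15,16-tetranorlabdan-19-oate
Conditions: H2O2 (30%), NaOH (cat.), MeOH, 0 °C
Reagents that add atoms: hydrogen peroxide OO
Why: Weitz–Scheffer nucleophilic epoxidation (as for isophorone oxide), in which attack at C8 and ring closure should occur on the α face, away from the axial C10 methyl that is 1,3 to C8.

Step 9
Reactants: 16 methyl 12-(benzyloxy)-7α,8α-epoxy-6-oxo-13,14,15,16-tetranorlabdan-19-oate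
Product: 17 methyl 12-(benzyloxy)-8α-hydroxy-13,14,15,16-tetranorlabd-6-en-19-oate
Conditions: N2H4·H2O, AcOH (cat.), MeOH, 0 → 40 °C
Reagents that add atoms: none
Why: Wharton transposition: the epoxy hydrazone fragments with loss of N2 to the allylic alcohol, removing the C6 oxygen while the C8–O bond, and so the 8α configuration, is untouched.

Step 10
Reactants: 17 methyl 12-(benzyloxy)-8α-hydroxy-13,14,15,16-tetranorlabd-6-en-19-oate
Product: 18 methyl 12-(benzyloxy)-8α-(triethylsilyloxy)-13,14,15,16-tetranorlabd-6-en-19-oate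
Conditions: Et3SiOTf, 2,6-lutidine, CH2Cl2, −78 °C
Reagents that add atoms: triethylsilyl triflate CC[Si](CC)(CC)OS(=O)(=O)C(F)(F)F
Why: Silyl triflate silylation of the tertiary alcohol, needed so that the later C12 iodide cannot cyclise onto O8 to an ambrox-type tetrahydrofuran.

Step 11
Reactants: 18 methyl 12-(benzyloxy)-8α-(triethylsilyloxy)-13,14,15,16-tetranorlabd-6-en-19-oate
Product: 19 methyl 12-hydroxy-8α-(triethylsilyloxy)-13,14,15,16-tetranorlabdan-19-oate
Conditions: H2 (1 atm), Pd/C, EtOAc, NaHCO3, rt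
Reagents that add atoms: none
Why: Heterogeneous hydrogenation saturates C6=C7 and hydrogenolyses the benzyl ether in one operation, with no stereocentre created and no other alkene yet present.

Step 12
Reactants: 19 methyl 12-hydroxy-8α-(triethylsilyloxy)-13,14,15,16-tetranorlabdan-19-oate
Product: 20 methyl 12-iodo-8α-(triethylsilyloxy)-13,14,15,16-tetranorlabdan-19-oate
Conditions: I2, PPh3, imidazole, CH2Cl2, 0 °C → rt
Reagents that add atoms: iodine II
Why: Appel-type iodination (SN2 at the primary alkoxyphosphonium) under buffered conditions that the tertiary silyl ether should survive.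

Step 13
Reactants: 21 (R)-2,2-dimethyl-1,3-dioxolane-4-carbaldehyde
Product: 22 (S)-4-ethynyl-2,2-dimethyl-1,3-dioxolane
Conditions: dimethyl (1-diazo-2-oxopropyl)phosphonate, K2CO3, MeOH, 0 °C → rt
Reagents that add atoms: dimethyl (1-diazo-2-oxopropyl)phosphonate COP(=O)(OC)C(=[N+]=[N-])C(C)=O
Why: Ohira–Bestmann (Seyferth–Gilbert) homologation turns the aldehyde into the terminal alkyne without involving the stereocentre, which becomes C14.

Step 14
Reactants: 22 (S)-4-ethynyl-2,2-dimethyl-1,3-dioxolane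
Product: 24 (R)-4-(1-bromoethenyl)-2,2-dimethyl-1,3-dioxolane (same spatial arrangement as 22), via alkenylborane 23 (not isolated)
Conditions: 9-Br-9-BBN, CH2Cl2, 0 °C; then AcOH, 0 °C → rt
Reagents that add atoms: B-bromo-9-borabicyclo[3.3.1]nonane BrB1C2CCCC1CCC2
Why: Haloboration adds B–Br cis across the alkyne with bromine on the internal carbon, and protodeboronation with acetic acid then gives the 2-bromo-1-alkene.

Step 15
Reactants: 20 methyl 12-iodo-8α-(triethylsilyloxy)-13,14,15,16-tetranorlabdan-19-oate; 24 (R)-4-(1-bromoethenyl)-2,2-dimethyl-1,3-dioxolane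
Product: 26 methyl (14S)-14,15-(isopropylidenedioxy)-8α-(triethylsilyloxy)labd-13(16)-en-19-oate, via alkylzinc iodide 25 (not isolated)
Conditions: Zn dust, LiCl, THF, 40 °C; then 24, Pd(OAc)2 (5 mol %), SPhos (10 mol %), THF, 40 °C
Reagents that add atoms: none
Why: Zinc insertion and sp3–sp2 Negishi coupling forge C12–C13 and deliver the 1,1-disubstituted alkene directly, with C14 coming unchanged from the chiral pool.

Step 16
Reactants: 26 methyl (14S)-14,15-(isopropylidenedioxy)-8α-(triethylsilyloxy)labd-13(16)-en-19-oate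
Product: 27 (14S)-14,15-(isopropylidenedioxy)-8α-(triethylsilyloxy)labd-13(16)-en-19-oic acid
Conditions: n-PrSLi, HMPA, rt; cold dilute HCl to pH 4
Reagents that add atoms: none
Why: SN2 demethylation by thiolate at the O-methyl carbon frees the hindered axial acid, whose shielded carbonyl resists saponification.

Step 17
Reactants: 27 (14S)-14,15-(isopropylidenedioxy)-8α-(triethylsilyloxy)labd-13(16)-en-19-oic acid
Product: 28 (14S)-8α,14,15-trihydroxylabd-13(16)-en-19-oic acid (CNP0216809.1)
Conditions: AcOH/THF/H2O (3:1:1), 45 °C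
Reagents that add atoms: none
Why: Mild acid hydrolysis should remove the acetonide and the tertiary triethylsilyl ether without ionising the tertiary C8 alcohol or the allylic C14 alcohol.

Compound list
1 | (3S,7aR)-3-isopropyl-7a-methyltetrahydropyrrolo[2,1-b][1,3]oxazol-5(6H)-one | CC(C)[C@H]1CO[C@]2(C)CCC(=O)N12 | starting material
2 | (3S,7aR)-3-isopropyl-6,7a-dimethyltetrahydropyrrolo[2,1-b][1,3]oxazol-5(6H)-one (C6 epimers) | CC(C)[C@H]1CO[C@]2(C)CC(C)C(=O)N12 | intermediate
3 | 1,3-dibromopropane | BrCCCBr | starting material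
4 | (3S,6S,7aR)-6-(3-bromopropyl)-3-isopropyl-6,7a-dimethyltetrahydropyrrolo[2,1-b][1,3]oxazol-5(6H)-one | CC(C)[C@H]1CO[C@]2(C)C[C@](C)(CCCBr)C(=O)N12 | intermediate
5 | methyl (2S)-5-bromo-2-methyl-2-(2-oxopropyl)pentanoate | COC(=O)[C@](C)(CC(C)=O)CCCBr | intermediate
6 | pentane-2,4-dione | CC(=O)CC(C)=O | starting material
7 | benzyl 2-bromoethyl ether | BrCCOCc1ccccc1 | starting material
8 | 3-[2-(benzyloxy)ethyl]pentane-2,4-dione | CC(=O)C(CCOCc1ccccc1)C(C)=O | intermediate
9 | 3-[2-(benzyloxy)ethyl]-4-oxopent-2-en-2-yl trifluoromethanesulfonate (E/Z mixture) | CC(=O)C(CCOCc1ccccc1)=C(C)OS(=O)(=O)C(F)(F)F | intermediate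
10 | [(4S)-4-(methoxycarbonyl)-4-methyl-6-oxoheptyl]zinc bromide | COC(=O)[C@](C)(CC(C)=O)CCC[Zn]Br | intermediate
11 | methyl (2S)-7-acetyl-9-(benzyloxy)-2,6-dimethyl-2-(2-oxopropyl)non-6-enoate (E/Z mixture) | COC(=O)[C@](C)(CC(C)=O)CCCC(C)=C(CCOCc1ccccc1)C(C)=O | intermediate
12 | ring-A Michael adduct, methyl 2-acetyl-3-[5-(benzyloxy)-2-oxopentan-3-yl]-1,3-dimethylcyclohexane-1-carboxylate (C4, C5, C10 as in 15; C9 epimers) | O(Cc1ccccc1)CCC(C(C)=O)[C@@]1(C)CCC[C@](C)(C(=O)OC)[C@@H]1C(C)=O | intermediate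
13 | methyl 12-(benzyloxy)-8-hydroxy-6-oxo-13,14,15,16-tetranorlabdan-19-oate (C8 and C9 epimers) | O(Cc1ccccc1)CCC1[C@@]2(C)CCC[C@](C)(C(=O)OC)[C@@H]2C(=O)CC1(C)O | intermediate
14 | methyl 12-(benzyloxy)-6-oxo-13,14,15,16-tetranorlabd-8-en-19-oate | O(Cc1ccccc1)CCC=1[C@@]2(C)CCC[C@](C)(C(=O)OC)[C@@H]2C(=O)CC1C | intermediate
15 | methyl 12-(benzyloxy)-6-oxo-13,14,15,16-tetranorlabd-7-en-19-oate (5α-H; 9α-H; 10β-CH3; 4β-CO2CH3) | O(Cc1ccccc1)CC[C@@H]1[C@@]2(C)CCC[C@](C)(C(=O)OC)[C@@H]2C(=O)C=C1C | intermediate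
16 | methyl 12-(benzyloxy)-7α,8α-epoxy-6-oxo-13,14,15,16-tetranorlabdan-19-oate | O(Cc1ccccc1)CC[C@@H]1[C@@]2(C)CCC[C@](C)(C(=O)OC)[C@@H]2C(=O)[C@@H]3[C@@]1(C)O3 | intermediate
17 | methyl 12-(benzyloxy)-8α-hydroxy-13,14,15,16-tetranorlabd-6-en-19-oate | O(Cc1ccccc1)CC[C@@H]1[C@@]2(C)CCC[C@](C)(C(=O)OC)[C@@H]2C=C[C@@]1(C)O | intermediate
18 | methyl 12-(benzyloxy)-8α-(triethylsilyloxy)-13,14,15,16-tetranorlabd-6-en-19-oate | O(Cc1ccccc1)CC[C@@H]1[C@@]2(C)CCC[C@](C)(C(=O)OC)[C@@H]2C=C[C@@]1(C)O[Si](CC)(CC)CC | intermediate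
19 | methyl 12-hydroxy-8α-(triethylsilyloxy)-13,14,15,16-tetranorlabdan-19-oate | OCC[C@@H]1[C@@]2(C)CCC[C@](C)(C(=O)OC)[C@@H]2CC[C@@]1(C)O[Si](CC)(CC)CC | intermediate
20 | methyl 12-iodo-8α-(triethylsilyloxy)-13,14,15,16-tetranorlabdan-19-oate | ICC[C@@H]1[C@@]2(C)CCC[C@](C)(C(=O)OC)[C@@H]2CC[C@@]1(C)O[Si](CC)(CC)CC | intermediate
21 | (R)-2,2-dimethyl-1,3-dioxolane-4-carbaldehyde | O=C[C@H]1COC(C)(C)O1 | starting material
22 | (S)-4-ethynyl-2,2-dimethyl-1,3-dioxolane | C#C[C@H]1COC(C)(C)O1 | intermediate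
23 | 9-[(Z)-2-bromo-2-(2,2-dimethyl-1,3-dioxolan-4-yl)ethenyl]-9-borabicyclo[3.3.1]nonane | Br/C(=C\B1C2CCCC1CCC2)[C@H]3COC(C)(C)O3 | intermediate
24 | (R)-4-(1-bromoethenyl)-2,2-dimethyl-1,3-dioxolane | C=C(Br)[C@H]1COC(C)(C)O1 | intermediate
25 | alkylzinc iodide from 20 (C12–ZnI) | I[Zn]CC[C@@H]1[C@@]2(C)CCC[C@](C)(C(=O)OC)[C@@H]2CC[C@@]1(C)O[Si](CC)(CC)CC | intermediate
26 | methyl (14S)-14,15-(isopropylidenedioxy)-8α-(triethylsilyloxy)labd-13(16)-en-19-oate | C=C(CC[C@@H]1[C@@]2(C)CCC[C@](C)(C(=O)OC)[C@@H]2CC[C@@]1(C)O[Si](CC)(CC)CC)[C@H]3COC(C)(C)O3 | intermediate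
27 | (14S)-14,15-(isopropylidenedioxy)-8α-(triethylsilyloxy)labd-13(16)-en-19-oic acid | C=C(CC[C@@H]1[C@@]2(C)CCC[C@](C)(C(=O)O)[C@@H]2CC[C@@]1(C)O[Si](CC)(CC)CC)[C@H]3COC(C)(C)O3 | intermediate
28 | (14S)-8α,14,15-trihydroxylabd-13(16)-en-19-oic acid (CNP0216809.1) | C=C(CC[C@@H]1[C@@]2(C)CCC[C@](C)(C(=O)O)[C@@H]2CC[C@@]1(C)O)[C@H](O)CO | target

Total step count: 17. Longest linear sequence: 13 steps (steps 1–3, 6–12, 15–17).

Steps most likely to fail

Step 7. The Michael addition onto the twisted, tetrasubstituted enone may be outrun by base-induced deconjugation of the acceptor, by attack of the C7 enolate on the ester carbonyl (Claisen-type closure), or by the wrong aldol direction, so that ring A never closes cleanly. The fallback sets out from bromide 5 and stages the two bond formations under Lewis-acid control. Thermodynamic silylation (TBSCl, NaI, Et3N, MeCN) should give methyl (2S)-5-bromo-2-methyl-2-[(Z)-2-(tert-butyldimethylsilyloxy)prop-1-enyl]pentanoate F1. Coupling with 9 as in step 6 gives the enol-silane enone F2. A TiCl4-promoted intramolecular Mukaiyama–Michael addition (CH2Cl2, −78 °C) then closes ring A to diketone 12, now isolated. KOtBu treatment followed by the quench and reconjugation of step 7 closes ring B, and the route is rejoined at 15.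

Step 8. Alkaline peroxide may re-enolise the enone towards C9 (dienolate formation) and erode the kinetically set C9 configuration, or epoxidise both faces. The fallback sets out from 15 (whatever its C9 ratio) and resets C9 by hydrogenation. Chloranil in refluxing t-BuOH should dehydrogenate 15 through its dienol to methyl 12-(benzyloxy)-6-oxo-13,14,15,16-tetranorlabda-7,9(11)-dien-19-oate F3. Its 7,8-bond is epoxidised as in step 8 to the 7α,8α-epoxide F4, and Wharton transposition gives the 6,9(11)-dien-8α-ol F5, which is silylated to its triethylsilyl ether F6. Hydrogenation over Pd/C then saturates both alkenes and removes the benzyl group; H-9 should arrive from the open α face, since the β face is shielded by the C17 and C20 methyls. The route is rejoined at 19.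

Step 9. Condensation of hydrazine with the C6 carbonyl, which is hindered by the two quaternary carbons flanking C5, may be too slow, so that hydrazine opens the epoxide instead. The fallback sets out from 16 and avoids any addition at C6. SmI2 (THF/MeOH, −78 °C) should cleave the Cα–O bond to methyl 12-(benzyloxy)-8α-hydroxy-6-oxo-13,14,15,16-tetranorlabdan-19-oate F7. Its kinetic C7 enolate (KN(SiMe3)2, then PhNTf2) gives the 6-en-6-yl triflate F8. Reduction with Pd(OAc)2, PPh3, HCO2H and Bu3N (DMF, 60 °C) gives the alkene, and the route is rejoined at 17.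

Further compounds
F1 | step 7 | methyl (2S)-5-bromo-2-methyl-2-[(Z)-2-(tert-butyldimethylsilyloxy)prop-1-enyl]pentanoate | COC(=O)[C@](C)(/C=C(\O[Si](C)(C)C(C)(C)C)C)CCCBr
F2 | step 7 | methyl (2S)-7-acetyl-9-(benzyloxy)-2,6-dimethyl-2-[(Z)-2-(tert-butyldimethylsilyloxy)prop-1-enyl]non-6-enoate | COC(=O)[C@](C)(/C=C(\O[Si](C)(C)C(C)(C)C)C)CCCC(C)=C(CCOCc1ccccc1)C(C)=O
F3 | step 8 | methyl 12-(benzyloxy)-6-oxo-13,14,15,16-tetranorlabda-7,9(11)-dien-19-oate | O(Cc1ccccc1)CC=C1[C@@]2(C)CCC[C@](C)(C(=O)OC)[C@@H]2C(=O)C=C1C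
F4 | step 8 | methyl 12-(benzyloxy)-7α,8α-epoxy-6-oxo-13,14,15,16-tetranorlabd-9(11)-en-19-oate | O(Cc1ccccc1)CC=C1[C@@]2(C)CCC[C@](C)(C(=O)OC)[C@@H]2C(=O)[C@@H]3[C@@]1(C)O3
F5 | step 8 | methyl 12-(benzyloxy)-8α-hydroxy-13,14,15,16-tetranorlabda-6,9(11)-dien-19-oate | O(Cc1ccccc1)CC=C1[C@@]2(C)CCC[C@](C)(C(=O)OC)[C@@H]2C=C[C@@]1(C)O
F6 | step 8 | methyl 12-(benzyloxy)-8α-(triethylsilyloxy)-13,14,15,16-tetranorlabda-6,9(11)-dien-19-oate | O(Cc1ccccc1)CC=C1[C@@]2(C)CCC[C@](C)(C(=O)OC)[C@@H]2C=C[C@@]1(C)O[Si](CC)(CC)CC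
F7 | step 9 | methyl 12-(benzyloxy)-8α-hydroxy-6-oxo-13,14,15,16-tetranorlabdan-19-oate | O(Cc1ccccc1)CC[C@@H]1[C@@]2(C)CCC[C@](C)(C(=O)OC)[C@@H]2C(=O)C[C@@]1(C)O
F8 | step 9 | methyl 12-(benzyloxy)-8α-hydroxy-6-(trifluoromethylsulfonyloxy)-13,14,15,16-tetranorlabd-6-en-19-oate | O(Cc1ccccc1)CC[C@@H]1[C@@]2(C)CCC[C@](C)(C(=O)OC)[C@@H]2C(OS(=O)(=O)C(F)(F)F)=C[C@@]1(C)O
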